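If you want this flask's product at 25 s, ask first how much product the dissolved gas can hold.

    gas phase ⇌ dissolved gas, rate k1*(csat - [dissolved gas]) (k1 = 0.11 /s, csat = 53 mM)
    starting material + dissolved gas ⇌ product (K2 = 28 /M, k2 = 1.3 /M/s)
    dissolved gas + protic impurity → quenched reagent (k3 = 9.8 /M/s)
    starting material ⇌ dormant form (K4 = 17, k4 = 0.060 /s)

starting material 0.20 M; gas phase 53 mM (held); protic impurity 0.0100 M; time 25 s

1. amount of product at 25 s, in percent of the starting material charged
2. concentration of dissolved gas in solution at 25 s, in percent of saturation

**Holding ratio.** At balance, the product step keeps product over free starting material at its equilibrium constant times the dissolved gas. At saturation that is 1.48, the holding ratio, and you scale it down by the gas actually present.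

**Gas first.** The dormancy step, both ways, leaves 24.8% of the charge free at 25 s. Transfer can deliver 72.9% of the charge, far more than the impurity, so I drop the impurity at the end. Supply balanced against transfer and the product step gives 0.0334 M, and free filling gives 0.0496 M. I take the middle, 0.0415 M, or 78.3% of saturation.

**Way one: balance.** The scaled ratio times the free share gives 28.9% of the charge. That product comes out of the same charge, so put it back and go round: 22.4%.

**Way two: flow.** The return constant is 0.0464 /s, a half-life of 14.9 s. Counting the return step alone, product covers 68.7% of its way to balance over 25 s. The first answer becomes 19.8%, and going round gives 16.5%.

**Which cheats.** Both do. Way one takes balance as standing at 25 s, with the gas and free share of that moment. Way two counts the return step alone, but with my gas and free share the step relaxes both ways at about 0.165 /s, a half-life of 4.20 s, shorter than 14.9 s, so its discount is rough. I commit to way two's 16.5% as a rough estimate.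

**The forecast.** It gave 15.5% (13.5% to 17.5%) and 77% (71% to 83%): “product therefore levels off near 0.03 M as the reverse step catches up”. My product and gas both stand above it.

**The flask.** The simulation gives 16.1% and 75.3%. With 17.6% free, product over starting material is 0.915, less than the holding ratio at that gas, 1.11. The neighbouring flask, left until 1.5 min, holds 0.0544 M of gas, so its ratio is 1.52. Its product over its 6.37% of starting material is 1.76, more than that, and its product stands at 11.2%.

The rate constants come from no measurement, and the outcome is calculated.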